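**Retrosynthetic overview**
1. Locants follow caryophyllane (bicyclo[7.2.0]undecane) numbering: C1/C9 are the ring-fusion carbons (C1 next to the CMe2 carbon C11), C4 carries the methyl group and the ring oxygen, C5 the CH2 link, C8 the exocyclic CH2. The dihydropyran is cut last across O–C4 and CH2–C5: hetero-Diels–Alder reaction of the o-quinone methide of trione 20 with the E-C4=C5 alkene of (1R,9S)-β-caryophyllene 18.
2. 18 comes from the 5-hydroxy-3-ene 15 by reductive allylic transposition, and the exocyclic CH2 from the C8 ketone 13 by methylenation.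
3. The nine-membered ring comes from cyclopentanol 10 by anionic oxy-Cope ring expansion: C1–C2 is made while the temporary bond C4–C8 is broken. Enabling feature: C8 is a latent ketone whose alpha carbon C9 is a cyclobutane carbon, so C1=C9–C8(O−)–C4–C3=C2 is a 3-oxy-1,5-diene once C4 (already bearing the methyl group) and C8 are tied into a five-membered ring.
4. 10 comes from a cyclobutenyllithium (from 3,3-dimethylcyclobutanone) and cyclopentanone 6. The two stereocentres of 6 are set by one catalytic desymmetrising reduction of a 2,2-disubstituted cyclopentane-1,3-dione, and every later stereocentre is relayed from them.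
5. Ring order: cyclobutane (bought), five-membered ring (bought, temporary), nine-membered ring (step 7), dearomatised trione ring (step 11), dihydropyran (step 12).

Key step: step 7

Remark: compounds 3–5 are carried as mixtures of epimers at sulfur, and the sulfur centre is left undefined in their SMILES.
Remark: RuCl[(S,S)-TsDPEN](p-cymene) is assumed to deliver the 3S carbinol in step 2; if the sense is opposite, the (R,R) complex is used and nothing else changes.
Remark: 19 is assumed to be purchased, and triones 20 and 21 are drawn as one enol tautomer.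

Step 1
Reactants: 1 2-methylcyclopentane-1,3-dione; 2 phenyl vinyl sulfoxide
Product: 3 2-methyl-2-[2-(phenylsulfinyl)ethyl]cyclopentane-1,3-dione
Conditions: DBU (0.1 equiv), MeCN, 60 °C
Reagents that add atoms: none
Why: Michael addition of the acidic 2-alkyl-1,3-dione to the vinyl sulfoxide alkylates the doubly activated carbon, and the sulfinylethyl arm is a masked vinyl group still much larger than methyl, which step 2 needs; no stereocentre of consequence is formed.

Step 2
Reactants: 3 2-methyl-2-[2-(phenylsulfinyl)ethyl]cyclopentane-1,3-dione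
Product: 4 (2S,3S)-3-hydroxy-2-methyl-2-[2-(phenylsulfinyl)ethyl]cyclopentan-1-one
Conditions: RuCl[(S,S)-TsDPEN](p-cymene) (1 mol %), HCO2H/Et3N (5:2), CH2Cl2, 30 °C
Reagents that add atoms: none
Why: Noyori-type asymmetric transfer hydrogenation desymmetrises the prochiral dione, the catalyst choosing one enantiotopic carbonyl and hydride arriving anti to the larger sulfinylethyl arm, so that C3 (S) and the quaternary C2 (S) are set in one event with OH cis to that arm.

Step 3
Reactants: 4 (2S,3S)-3-hydroxy-2-methyl-2-[2-(phenylsulfinyl)ethyl]cyclopentan-1-one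
Product: 5 (2S,3S)-3-[(tert-butyldimethylsilyl)oxy]-2-methyl-2-[2-(phenylsulfinyl)ethyl]cyclopentan-1-one
Conditions: TBSCl, imidazole, DMF, 40 °C
Reagents that add atoms: tert-butyldimethylsilyl chloride (TBSCl), CC(C)(C)[Si](C)(C)Cl
Why: Imidazole-mediated silyl ether formation protects the secondary alcohol as a bulky group that will shield one ring face in step 6; no stereocentre is touched.

Step 4
Reactants: 5 (2S,3S)-3-[(tert-butyldimethylsilyl)oxy]-2-methyl-2-[2-(phenylsulfinyl)ethyl]cyclopentan-1-one
Product: 6 (2S,3S)-3-[(tert-butyldimethylsilyl)oxy]-2-ethenyl-2-methylcyclopentan-1-one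
Conditions: CaCO3, toluene, 110 °C
Reagents that add atoms: none
Why: Sulfoxide pyrolysis (thermal syn elimination) can only take a hydrogen from the CH2 next to the quaternary carbon and so unmasks the vinyl group, now cis to the silyloxy group; both stereocentres are untouched.

Step 5
Reactants: 7 3,3-dimethylcyclobutan-1-one
Product: 8 N'-(3,3-dimethylcyclobutylidene)-2,4,6-tri(propan-2-yl)benzenesulfonohydrazide
Conditions: TrisNHNH2, HCl (cat.), MeOH, rt
Reagents that add atoms: 2,4,6-tri(propan-2-yl)benzenesulfonohydrazide (TrisNHNH2), CC(C)c1cc(C(C)C)c(S(=O)(=O)NN)c(C(C)C)c1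
Why: Acid-catalysed hydrazone formation prepares the ketone for the Shapiro reaction; the ketone is symmetric, so no regio- or stereochemical question arises.

Step 6
Reactants: 8 N'-(3,3-dimethylcyclobutylidene)-2,4,6-tri(propan-2-yl)benzenesulfonohydrazide; 6 (2S,3S)-3-[(tert-butyldimethylsilyl)oxy]-2-ethenyl-2-methylcyclopentan-1-one
Product: 10 (1S,2S,3S)-3-[(tert-butyldimethylsilyl)oxy]-1-(3,3-dimethylcyclobut-1-en-1-yl)-2-ethenyl-2-methylcyclopentan-1-ol, via (3,3-dimethylcyclobut-1-en-1-yl)lithium 9 (not isolated)
Conditions: 8, n-BuLi (2.1 equiv), THF, −78 → 0 °C; then 6, −78 °C; aq NH4Cl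
Reagents that add atoms: none
Why: The Shapiro reaction (dianion, loss of sulfinate and N2) gives the cyclobutenyllithium, whose 1,2-addition to the ketone occurs on the face syn to the methyl group and anti to the vinyl and silyloxy groups, setting the carbinol centre (1S) with the two alkenyl groups trans.

Step 7
Reactants: 10 (1S,2S,3S)-3-[(tert-butyldimethylsilyl)oxy]-1-(3,3-dimethylcyclobut-1-en-1-yl)-2-ethenyl-2-methylcyclopentan-1-ol
Product: 13 (1R,3E,5S,9S)-5-[(tert-butyldimethylsilyl)oxy]-4,11,11-trimethylbicyclo[7.2.0]undec-3-en-8-one, via potassium alkoxide 11 (not isolated), via potassium enolate 12 (not isolated)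
Conditions: KH, 18-crown-6, THF, 0 °C → rt; then MeOH, rt
Reagents that add atoms: none
Why: KH forms the potassium alkoxide, whose charge-accelerated [3,3]-sigmatropic shift (anionic oxy-Cope rearrangement) passes through a chair array C1=C9–C8···C4–C3=C2 with the bonds C8–C7 and C4–C5 equatorial, so that C1–C2 forms as C4–C8 breaks and enolate 12 results. The closest known reaction type is the anionic oxy-Cope ring expansion of trans-1,2-dialkenylcyclopentanols to (E)-cyclonon-5-enones. The nine-membered ring is closed by a four-atom ring expansion of the five-membered ring, the new bond joining the two termini of the 1,5-diene across the six-membered chair rather than by an exo or endo chain cyclisation. C1 is set by chirality transfer from C4 and C8 through the chair with the CMe2 carbon of the cyclobutene equatorial (1R from the 1S,2S carbinol), the E geometry of C3=C4 follows from the equatorial C4–C5 bond, and C9 is set when methanol protonates the enolate under equilibrating conditions (KOMe) to the trans ring fusion, the more stable one in bicyclo[7.2.0]undecan-8-ones. The step needs the [3,3] shift to win over a [1,3] shift and over loss of the alkenyl anion, and chair to win over boat; the trans arrangement of the two alkenyl groups, the partial release of cyclobutene strain and the crown-separated potassium alkoxide should secure this, while the C5 silyl ether stays outside the reacting array.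

Step 8
Reactants: 13 (1R,3E,5S,9S)-5-[(tert-butyldimethylsilyl)oxy]-4,11,11-trimethylbicyclo[7.2.0]undec-3-en-8-one
Product: 14 tert-butyldimethyl{[(1R,3E,5S,9S)-4,11,11-trimethyl-8-methylidenebicyclo[7.2.0]undec-3-en-5-yl]oxy}silane
Conditions: Ph3PCH3Br, KOtBu, toluene, 80 °C
Reagents that add atoms: methyltriphenylphosphonium bromide, C[P+](c1ccccc1)(c1ccccc1)c1ccccc1.[Br-]
Why: Wittig methylenation converts the C8 ketone into the exocyclic alkene; C9 is epimerisable under the basic conditions but already has its preferred trans configuration, and no new stereocentre forms.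

Step 9
Reactants: 14 tert-butyldimethyl{[(1R,3E,5S,9S)-4,11,11-trimethyl-8-methylidenebicyclo[7.2.0]undec-3-en-5-yl]oxy}silane
Product: 15 (1R,3E,5S,9S)-4,11,11-trimethyl-8-methylidenebicyclo[7.2.0]undec-3-en-5-ol
Conditions: TBAF, THF, rt
Reagents that add atoms: none
Why: Fluoride-mediated silyl ether cleavage frees the allylic alcohol without touching any stereocentre or alkene.

Step 10
Reactants: 15 (1R,3E,5S,9S)-4,11,11-trimethyl-8-methylidenebicyclo[7.2.0]undec-3-en-5-ol
Product: 18 (1R,4E,9S)-4,11,11-trimethyl-8-methylidenebicyclo[7.2.0]undec-4-ene [(−)-β-caryophyllene], via sulfonyl hydrazine 16 (not isolated), via allylic diazene 17 (not isolated)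
Conditions: 2-nitrobenzenesulfonyl hydrazide (NBSH), PPh3, DEAD, N-methylmorpholine, −30 → 23 °C
Reagents that add atoms: none
Why: Reductive 1,3-transposition of the allylic alcohol: Mitsunobu displacement by the sulfonyl hydrazide inverts C5, loss of sulfinic acid gives the allylic diazene, and its retro-ene loss of N2 delivers hydrogen to C3 and moves the double bond to C4=C5; after inversion the C5–N bond lies on the outer face of the E-alkene with C6 anti to C3, so the new alkene should form E as the C5 stereocentre is consumed.

Step 11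
Reactants: 19 2-methyl-1-(2,4,6-trihydroxyphenyl)propan-1-one
Product: 20 3,5-dihydroxy-4,6,6-trimethyl-2-(2-methylpropanoyl)cyclohexa-2,4-dien-1-one (norflavesone)
Conditions: MeI (3 equiv), NaOMe, MeOH, 0 °C → rt
Reagents that add atoms: iodomethane, CI
Why: Dearomatising C-methylation of the acylphloroglucinol (three enolate alkylations, two at one ring carbon and one at the other) gives the trimethylated trione; no stereocentre is formed.

Step 12
Reactants: 18 (1R,4E,9S)-4,11,11-trimethyl-8-methylidenebicyclo[7.2.0]undec-4-ene; 20 3,5-dihydroxy-4,6,6-trimethyl-2-(2-methylpropanoyl)cyclohexa-2,4-dien-1-one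
Product: 22 the target, (1R,4S,5R,9S)-configured dihydropyran adduct (caryophyllane locants), via o-quinone methide 21 (not isolated)
Conditions: Ag2O (1.5 equiv), TEMPO (0.2 equiv), toluene, rt
Reagents that add atoms: none
Why: Oxidation of the ring methyl group of 20 gives the o-quinone methide, which adds as a 1-oxadiene (inverse-demand hetero-Diels–Alder reaction, the carbonyl next to CMe2 supplying the oxygen, which bonds to the more substituted C4) suprafacially to the E-alkene, so C4 and C5 are set together with a trans ring fusion; the face is decided by which ring conformer reacts, and the target is the adduct on the Si,Si face of C4=C5, expected together with the Re,Re-face adduct (its 4R,5S diastereomer), from which it is separated.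

**Compound list**
1 | 2-methylcyclopentane-1,3-dione | CC1C(=O)CCC1=O | starting material
2 | phenyl vinyl sulfoxide | C=CS(=O)c1ccccc1 | starting material
3 | 2-methyl-2-[2-(phenylsulfinyl)ethyl]cyclopentane-1,3-dione | CC1(CCS(=O)c2ccccc2)C(=O)CCC1=O | intermediate
4 | (2S,3S)-3-hydroxy-2-methyl-2-[2-(phenylsulfinyl)ethyl]cyclopentan-1-one | C[C@]1(CCS(=O)c2ccccc2)[C@@H](O)CCC1=O | intermediate
5 | (2S,3S)-3-[(tert-butyldimethylsilyl)oxy]-2-methyl-2-[2-(phenylsulfinyl)ethyl]cyclopentan-1-one | C[C@]1(CCS(=O)c2ccccc2)[C@@H](O[Si](C)(C)C(C)(C)C)CCC1=O | intermediate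
6 | (2S,3S)-3-[(tert-butyldimethylsilyl)oxy]-2-ethenyl-2-methylcyclopentan-1-one | C[C@]1(C=C)[C@@H](O[Si](C)(C)C(C)(C)C)CCC1=O | intermediate
7 | 3,3-dimethylcyclobutan-1-one | CC1(C)CC(=O)C1 | starting material
8 | N'-(3,3-dimethylcyclobutylidene)-2,4,6-tri(propan-2-yl)benzenesulfonohydrazide | CC1(C)CC(=NNS(=O)(=O)c2c(C(C)C)cc(C(C)C)cc2C(C)C)C1 | intermediate
9 | (3,3-dimethylcyclobut-1-en-1-yl)lithium | [Li]C1=CC(C)(C)C1 | intermediate
10 | (1S,2S,3S)-3-[(tert-butyldimethylsilyl)oxy]-1-(3,3-dimethylcyclobut-1-en-1-yl)-2-ethenyl-2-methylcyclopentan-1-ol | C[C@]1(C=C)[C@@H](O[Si](C)(C)C(C)(C)C)CC[C@]1(O)C2=CC(C)(C)C2 | intermediate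
11 | potassium alkoxide of 10 | C[C@]1(C=C)[C@@H](O[Si](C)(C)C(C)(C)C)CC[C@]1([O-])C2=CC(C)(C)C2.[K+] | intermediate
12 | potassium enolate of 13 (C8=C9 enolate, C1 S, C5 S, 3E) | C1C[C@H](O[Si](C)(C)C(C)(C)C)/C(C)=C/C[C@@H]2/C(CC2(C)C)=C1\[O-].[K+] | intermediate
13 | (1R,3E,5S,9S)-5-[(tert-butyldimethylsilyl)oxy]-4,11,11-trimethylbicyclo[7.2.0]undec-3-en-8-one | O=C1CC[C@H](O[Si](C)(C)C(C)(C)C)/C(C)=C/C[C@@H]2[C@@H]1CC2(C)C | intermediate
14 | tert-butyldimethyl{[(1R,3E,5S,9S)-4,11,11-trimethyl-8-methylidenebicyclo[7.2.0]undec-3-en-5-yl]oxy}silane | C=C1CC[C@H](O[Si](C)(C)C(C)(C)C)/C(C)=C/C[C@@H]2[C@@H]1CC2(C)C | intermediate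
15 | (1R,3E,5S,9S)-4,11,11-trimethyl-8-methylidenebicyclo[7.2.0]undec-3-en-5-ol | C=C1CC[C@H](O)/C(C)=C/C[C@@H]2[C@@H]1CC2(C)C | intermediate
16 | N-[(1R,3E,5R,9S)-4,11,11-trimethyl-8-methylidenebicyclo[7.2.0]undec-3-en-5-yl]-2-nitrobenzenesulfonohydrazide | C=C1CC[C@@H](N(N)S(=O)(=O)c3ccccc3[N+](=O)[O-])/C(C)=C/C[C@@H]2[C@@H]1CC2(C)C | intermediate
17 | (1R,3E,5R,9S)-5-diazenyl-4,11,11-trimethyl-8-methylidenebicyclo[7.2.0]undec-3-ene | C=C1CC[C@@H](N=N)/C(C)=C/C[C@@H]2[C@@H]1CC2(C)C | intermediate
18 | (1R,4E,9S)-4,11,11-trimethyl-8-methylidenebicyclo[7.2.0]undec-4-ene, (−)-β-caryophyllene | C=C1CC/C=C(\C)CC[C@@H]2[C@@H]1CC2(C)C | intermediate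
19 | 2-methyl-1-(2,4,6-trihydroxyphenyl)propan-1-one | CC(C)C(=O)c1c(O)cc(O)cc1O | starting material
20 | 3,5-dihydroxy-4,6,6-trimethyl-2-(2-methylpropanoyl)cyclohexa-2,4-dien-1-one (norflavesone) | CC1=C(O)C(C)(C)C(=O)C(C(=O)C(C)C)=C1O | intermediate
21 | 3-hydroxy-6,6-dimethyl-4-methylidene-2-(2-methylpropanoyl)cyclohex-2-ene-1,5-dione (o-quinone methide) | C=C1C(=O)C(C)(C)C(=O)C(C(=O)C(C)C)=C1O | intermediate
22 | target CNP0497637.1, (1R,4S,5R,9S) dihydropyran adduct of 18 and 21 | C=C1CC[C@@H]2CC3=C(O[C@@]2(C)CC[C@@H]2[C@@H]1CC2(C)C)C(C)(C)C(=O)C(C(=O)C(C)C)=C3O | target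

Total step count: 12. Longest linear sequence: 10 steps (steps 1–4, 6–10 and 12).

**Steps most likely to fail**

Step 7. The [3,3] shift must make a bond at the cyclobutene carbon next to the quaternary CMe2 carbon. If that slows the rearrangement, the alkoxide may lose the cyclobutenyl anion by retro-addition, undergo a [1,3] shift to a seven-membered ketone, or pass its charge to the C5 oxygen by silyl migration. Equilibration at C9 may also favour the trans fusion less clearly in this 3-ene than in the 4-ene series. The fallback sets out from 10 and comes back at 13 without an alkoxide: a cyclisation-induced rearrangement under divalent palladium catalysis (PdCl2(MeCN)2, THF, rt). The metal activates the vinyl group, the cyclobutene attacks it through the same chair (C1–C2 bond), and the resulting C9 cation is quenched by cleavage of C4–C8 to the C8 enol; DBU then equilibrates the ketone to 13. No new compound is formed (F0).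

Step 10. Displacement at the ring carbinol may be slow or proceed with allylic transposition, and the ring may impose the Z-alkene. The fallback sets out from 15 and comes back at 18: MnO2 oxidation to enone F1, condensation with 4-methylbenzenesulfonohydrazide to tosylhydrazone F2, then catecholborane followed by NaOAc. Hydride addition to C=N and loss of sulfinate give an allylic diazene (17 or its C5 epimer F3) without any substitution step, and retro-ene loss of N2 moves the double bond to C4=C5.

Step 12. The quinone methide may dimerise or be consumed by the oxidant before it is trapped. The ring conformers exposing the Si,Si face may also react more slowly than those exposing the Re,Re face (the face from which caryophyllene oxide is formed), which would leave the target as the lesser adduct. The fallback sets out from 19 (with 18) and comes back at 22: double C-methylation of 19 (2 equiv MeI, NaOMe) to dimethylated trione F4, then a three-component Knoevenagel/hetero-Diels–Alder reaction of F4, paraformaldehyde and 18 (NaOAc, AcOH, 80 °C). This forms the same heterodiene 21 by condensation, without an oxidant, at a temperature where the less populated conformers should take a larger share; the adducts are separated as before.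

Further compounds
F0 | step 7 | none | none
F1 | step 10 | (1R,3E,9S)-4,11,11-trimethyl-8-methylidenebicyclo[7.2.0]undec-3-en-5-one | C=C1CCC(=O)/C(C)=C/C[C@@H]2[C@@H]1CC2(C)C
F2 | step 10 | N'-[(1R,3E,9S)-4,11,11-trimethyl-8-methylidenebicyclo[7.2.0]undec-3-en-5-ylidene]-4-methylbenzenesulfonohydrazide | C=C1CCC(=NNS(=O)(=O)c3ccc(C)cc3)/C(C)=C/C[C@@H]2[C@@H]1CC2(C)C
F3 | step 10 | (1R,3E,5S,9S)-5-diazenyl-4,11,11-trimethyl-8-methylidenebicyclo[7.2.0]undec-3-ene | C=C1CC[C@H](N=N)/C(C)=C/C[C@@H]2[C@@H]1CC2(C)C
F4 | step 12 | 2,2-dimethyl-6-(2-methylpropanoyl)cyclohexane-1,3,5-trione (enol form) | CC(C)C(=O)C1=C(O)CC(=O)C(C)(C)C1=O
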